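In a one-step world every G becomes the same product whatever vessel holds it, but here G has two paths of different order in [G], so the vessel matters.

    G + E → Z + E, rate k1*[G]^3*[E]/(1 + ([G]/Kh1)^3) (Kh1 = 0.12 M, k1 = 41000 M⁻³ s⁻¹)
    G → Q (k2 = 0.0088 s⁻¹)

| setting | alder | birch | larch | cedar |
|---|---|---|---|---|
| G | 0.11 M (fed, over 9.60 min) | 0.11 M | 0.11 M | 0.11 M |
| E | 0.11 mM | 0.11 mM | 0.11 mM | 0.11 mM |
| time | 12 min |  | 12 min |  |
| remark | all but G at the start; G goes in evenly over 9.60 min, the run ends at 12 min | a single well-mixed tank run continuously and read at steady state, 60.0 min in it on average | everything together in a closed stirred flask, run for 12 min | a single well-mixed tank run continuously and read at steady state, 12 min in it on average |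

- the stated concentrations are those of everything mixed, before any reaction; amounts are the same in each set-up
- the feed brings no volume worth counting
- run time (alder): 12 min

- the set-up with the highest share of Z in all that became Z or Q, at the outlet or at the end ("none" if the first two lie within 2 percentage points) (alder / birch / larch / cedar / none)
- share of Z in all that became Z or Q, at the outlet or at the end, alder
- share of Z in all that became Z or Q, at the outlet or at the end, birch
- share of Z in all that became Z or Q, at the outlet or at the end, larch
- share of Z in all that became Z or Q, at the outlet or at the end, cedar

The rate of step 1 over the rate of step 2 is the instantaneous selectivity, and E comes out of step 1 unchanged, so we hold [E] at 0.11 mM. We carry the crossing concentration Gx, the [G] at which the two steps run equally fast with the saturation term dropped, the square root of k2 over k1[E]: 0.0442 M. That term is 0.0499 at Gx. In logarithms, with that term dropped, the log of the selectivity is twice the log of [G]/Gx; this holds well below Kh1, but not at the start of larch, where the term is 0.770.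

Our reckoning takes birch first. Letting step 2 carry the loss, we put [G] in the birch tank at about 0.00337 M. The log of [G]/Gx is then −1.12, the log of the selectivity is −2.24, and the share of Z in birch is 0.577%. Larch starts higher than Gx at 0.11 M, while birch sits lower than Gx, so we expect larch to beat birch.

The forecast named larch as best, with 12% for alder, 0.57% for birch, 49.3% for larch and 8.9% for cedar, on the ground that “the batch flask, which spends its early time at high G, wins clearly”.

The simulation gives larch as best, with 12.3% for alder, 0.571% for birch, 49.4% for larch and 8.91% for cedar.

Larch starts at 2.49 Gx, where step 2 uses G at 0.29 of the rate of step 1, but at 0.936 min step 2 uses G at 1.9 times that rate. Half of the turnover of step 1 in larch is done by 0.197 min, earlier than the 0.936 min of step 2. The same flask charged with 0.066 M of G starts lower than larch, at 1.49 Gx, and gives a share of Z of 33.4%.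

The constants used here were set for the occasion; the rest is arithmetic.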